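## Retrosynthetic overview

1. Target 9 ⇒ silyl dienol ether 8 (from enone 7): the last bond made is C4–OMe, by oxidative γ-methoxylation; C4 (S) is set here.
2. Enone 7 ⇒ ketone 6 by α,β-dehydrogenation of the ring ketone.
3. Ketone 6 ⇒ enedione 4 + dimethylzinc + allyl acetate: asymmetric conjugate methylation sets C8 (R), and allylation of the enolate in the same flask sets the quaternary C6.
4. Enedione 4 ⇒ cyclohexanone 1 + arylglyoxal hydrate 2 by aldol condensation.
5. No ring is formed: the carbocycle is bought as cyclohexanone and the arene as the arylglyoxal.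

Atom labels used below (target numbering): ring C1 (C=O), C2=C3, C4 (OMe), C5 (CH2), C6 (quaternary); side-chain CH(CH3) = C8, aryl C=O = C7. In the target the OMe is cis to the side chain and trans to the allyl group.

Assumption: 2 is bought as a catalogue compound, and the hand of the phosphoramidite ligand is the one that adds methyl to the Re face of C8 (confirmed on the first run).

## Route

Step 1
Reactants: 1 cyclohexanone; 2 2,2-dihydroxy-1-(3,4-dimethoxyphenyl)ethan-1-one (3,4-dimethoxyphenylglyoxal monohydrate)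
Product: 4 (E)-2-[2-(3,4-dimethoxyphenyl)-2-oxoethylidene]cyclohexan-1-one, via aldol adduct 3 (not isolated)
Conditions: 1 (3 equiv), pyrrolidine (20 mol %), AcOH (20 mol %), 4 Å MS, toluene, 25 → 60 °C
Reagents that add atoms: none
Why: Amine-catalysed (enamine) aldol condensation of the ketone with the very electrophilic glyoxal aldehyde, with dehydration driven by conjugation to both carbonyls and giving the E-enedione (aroyl anti to the ring carbonyl); no stereocentre is formed.

Step 2
Reactants: 4 (E)-2-[2-(3,4-dimethoxyphenyl)-2-oxoethylidene]cyclohexan-1-one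
Product: 6 (2R)-2-[(2R)-1-(3,4-dimethoxyphenyl)-1-oxopropan-2-yl]-2-(prop-2-en-1-yl)cyclohexan-1-one, via methylzinc enolate 5 (not isolated)
Conditions: Cu(OTf)2 (3 mol %), (S,R,R)-binaphthol N,N-bis(1-phenylethyl)phosphoramidite (6 mol %), Me2Zn (2 equiv), toluene, −30 °C; then Pd(PPh3)4 (5 mol %), allyl acetate (3 equiv), 0 → 25 °C; aq NH4Cl
Reagents that add atoms: dimethylzinc, C[Zn]C; allyl acetate, C=CCOC(C)=O
Why: Copper–phosphoramidite asymmetric conjugate addition puts methyl on the Re face of the exocyclic CH (the only unhindered acceptor carbon of the enedione), setting C8 as R, and the tetrasubstituted zinc enolate is then allylated (Tsuji–Trost-type enolate allylation) anti to the aroyl group of the A(1,3)-locked C8 centre (C8–H in the enolate plane; the chelated model predicts the same face), setting the quaternary centre.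

Step 3
Reactants: 6 (2R)-2-[(2R)-1-(3,4-dimethoxyphenyl)-1-oxopropan-2-yl]-2-(prop-2-en-1-yl)cyclohexan-1-one
Product: 7 (6R)-6-[(2R)-1-(3,4-dimethoxyphenyl)-1-oxopropan-2-yl]-6-(prop-2-en-1-yl)cyclohex-2-en-1-one
Conditions: 2-iodoxybenzoic acid (IBX, 1.4 equiv), 4-methoxypyridine N-oxide (1.4 equiv), DMSO, 25 °C
Reagents that add atoms: none
Why: IBX α,β-dehydrogenation (Nicolaou) runs through the only easily formed enol (C1=C2; the other α-carbon is quaternary and the aryl ketone enolises much more slowly at its hindered tertiary C8), so the enone forms under base-free conditions without touching C6, C8 or the allyl group; no new stereocentre (the C6 descriptor is unchanged, same spatial arrangement).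

Step 4
Reactants: 7 (6R)-6-[(2R)-1-(3,4-dimethoxyphenyl)-1-oxopropan-2-yl]-6-(prop-2-en-1-yl)cyclohex-2-en-1-one
Product: 9 (4S,6S)-6-[(2R)-1-(3,4-dimethoxyphenyl)-1-oxopropan-2-yl]-4-methoxy-6-(prop-2-en-1-yl)cyclohex-2-en-1-one, via triisopropylsilyl dienol ether 8 (not isolated)
Conditions: i-Pr3SiOTf (1.3 equiv), Et3N (2 equiv), CH2Cl2, 0 °C; pentane, filter, evaporate; then Pd(O2CCF3)2 (10 mol %), duroquinone (1.5 equiv), Na2HPO4 (1 equiv), MeOH/CH2Cl2 1:3, −20 → 0 °C
Reagents that add atoms: methanol, CO; triisopropylsilyl trifluoromethanesulfonate, CC(C)[Si](OS(=O)(=O)C(F)(F)F)(C(C)C)C(C)C (its silyl group is in 8 only)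
Why: Proposed new method: oxidative γ-methoxylation of a 2-silyloxy-1,3-diene by divalent palladium, in which soft enolisation gives 8 by γ-deprotonation (the α'-carbon is quaternary), the pseudoaxial allyl olefin and the diene chelate the electrophilic metal on the allyl face, methanol attacks the free diene terminus C4 from outside and anti to palladium (hence trans to allyl, 4S), and the resulting 1-silyloxy-π-allyl palladium gives up its silyl group to methanol and collapses to the enone and zerovalent palladium, which duroquinone reoxidises (it is chosen because, unlike benzoquinone, it does not undergo Diels–Alder addition to 8); the closest known reactions are the Bäckvall 1,4-dialkoxylation of conjugated dienes (trans-alkoxypalladation to a π-allyl) and the Saegusa–Ito oxidation (collapse of a silyloxy-allyl palladium), and the bulky silyl group with a weakly coordinating carboxylate is meant to suppress the Saegusa-type silicon-to-palladium transfer and β-hydride loss.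

## Compound list

1 | cyclohexanone | O=C1CCCCC1 | starting material
2 | 2,2-dihydroxy-1-(3,4-dimethoxyphenyl)ethan-1-one (3,4-dimethoxyphenylglyoxal monohydrate) | COc1ccc(cc1OC)C(=O)C(O)O | starting material
3 | 2-[2-(3,4-dimethoxyphenyl)-1-hydroxy-2-oxoethyl]cyclohexan-1-one (aldol adduct, racemic diastereomer mixture) | O=C1CCCCC1C(O)C(=O)c1ccc(OC)c(OC)c1 | intermediate
4 | (E)-2-[2-(3,4-dimethoxyphenyl)-2-oxoethylidene]cyclohexan-1-one | O=C1CCCC/C1=C\C(=O)c1ccc(OC)c(OC)c1 | intermediate
5 | methyl{[2-[(2R)-1-(3,4-dimethoxyphenyl)-1-oxopropan-2-yl]cyclohex-1-en-1-yl]oxy}zinc (methylzinc enolate) | C[Zn]OC1=C(CCCC1)[C@@H](C)C(=O)c1ccc(OC)c(OC)c1 | intermediate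
6 | (2R)-2-[(2R)-1-(3,4-dimethoxyphenyl)-1-oxopropan-2-yl]-2-(prop-2-en-1-yl)cyclohexan-1-one | C=CC[C@@]1([C@@H](C)C(=O)c2ccc(OC)c(OC)c2)CCCCC1=O | intermediate
7 | (6R)-6-[(2R)-1-(3,4-dimethoxyphenyl)-1-oxopropan-2-yl]-6-(prop-2-en-1-yl)cyclohex-2-en-1-one | C=CC[C@@]1([C@@H](C)C(=O)c2ccc(OC)c(OC)c2)CCC=CC1=O | intermediate
8 | {[(6S)-6-[(2R)-1-(3,4-dimethoxyphenyl)-1-oxopropan-2-yl]-6-(prop-2-en-1-yl)cyclohexa-1,3-dien-1-yl]oxy}tri(propan-2-yl)silane | C=CC[C@@]1([C@@H](C)C(=O)c2ccc(OC)c(OC)c2)CC=CC=C1O[Si](C(C)C)(C(C)C)C(C)C | intermediate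
9 | (4S,6S)-6-[(2R)-1-(3,4-dimethoxyphenyl)-1-oxopropan-2-yl]-4-methoxy-6-(prop-2-en-1-yl)cyclohex-2-en-1-one | C=CC[C@@]1([C@@H](C)C(=O)c2ccc(OC)c(OC)c2)C[C@H](OC)C=CC1=O | target

## Step count and risks

Total steps: 4 (step 4 is telescoped; 8 is freed of ammonium salt by filtration but not purified). Longest linear sequence: 4.

Steps most likely to fail:

**Step 4 (the proposed new step).** Possible failures are Wacker-type attack on the allyl olefin, β-hydride loss to the 2,4-dienone followed by Cope rearrangement and aromatisation, simple protodesilylation back to 7, or the wrong face at C4. The fallback uses known chemistry, sets out from 7 and comes back at 9. γ-C–H oxidation of the enone with Rh2(cap)4 (cap = caprolactamate, 1 mol %), t-BuOOH and K2CO3 in CH2Cl2 at 25 °C gives (5S)-5-[(2R)-1-(3,4-dimethoxyphenyl)-1-oxopropan-2-yl]-5-(prop-2-en-1-yl)cyclohex-2-ene-1,4-dione F3. Reagent-controlled 1,2-reduction of the unhindered C4 carbonyl with (R)-2-methyl-CBS-oxazaborolidine and catecholborane (toluene, −78 °C; the antipode if a Mosher assay shows the other sense) gives (4S,6S)-4-hydroxy-6-[(2R)-1-(3,4-dimethoxyphenyl)-1-oxopropan-2-yl]-6-(prop-2-en-1-yl)cyclohex-2-en-1-one F4. O-Methylation under non-basic conditions (MeI, Ag2O, CH2Cl2, 25 °C) then gives 9.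

**Step 2 (tandem conjugate addition and allylation).** The risks are low diastereoselectivity or poor conversion in forming the quaternary centre from a hindered zinc enolate. The fallback sets out from 4 and comes back at 6, replacing substrate-controlled intermolecular allylation by ligand-controlled decarboxylative allylation. The copper-catalysed methyl addition is run as before and enolate 5 is quenched with allyl chloroformate to give prop-2-en-1-yl 2-[(2R)-1-(3,4-dimethoxyphenyl)-1-oxopropan-2-yl]cyclohex-1-en-1-yl carbonate F1. Treatment with Pd2(dba)3 and (R)-t-Bu-PHOX in toluene at 25 °C then gives 6 by Tsuji–Stoltz decarboxylative allylic alkylation.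

**Step 3 (dehydrogenation).** The risks are over-oxidation to the dienone or attack at the side-chain ketone. The fallback sets out from 6 and comes back at 7 through a defined enol derivative. Soft enolisation (Me3SiOTf, Et3N, CH2Cl2, 0 °C) gives {[(6R)-6-[(2R)-1-(3,4-dimethoxyphenyl)-1-oxopropan-2-yl]-6-(prop-2-en-1-yl)cyclohex-1-en-1-yl]oxy}trimethylsilane F2, and Saegusa–Ito oxidation with Pd(OAc)2 (1.05 equiv) in MeCN at 25 °C gives 7.

## Further compounds

F1 | step 2 | prop-2-en-1-yl 2-[(2R)-1-(3,4-dimethoxyphenyl)-1-oxopropan-2-yl]cyclohex-1-en-1-yl carbonate | C=CCOC(=O)OC1=C(CCCC1)[C@@H](C)C(=O)c1ccc(OC)c(OC)c1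
F2 | step 3 | {[(6R)-6-[(2R)-1-(3,4-dimethoxyphenyl)-1-oxopropan-2-yl]-6-(prop-2-en-1-yl)cyclohex-1-en-1-yl]oxy}trimethylsilane | C=CC[C@@]1([C@@H](C)C(=O)c2ccc(OC)c(OC)c2)CCCC=C1O[Si](C)(C)C
F3 | step 4 | (5S)-5-[(2R)-1-(3,4-dimethoxyphenyl)-1-oxopropan-2-yl]-5-(prop-2-en-1-yl)cyclohex-2-ene-1,4-dione | C=CC[C@@]1([C@@H](C)C(=O)c2ccc(OC)c(OC)c2)CC(=O)C=CC1=O
F4 | step 4 | (4S,6S)-4-hydroxy-6-[(2R)-1-(3,4-dimethoxyphenyl)-1-oxopropan-2-yl]-6-(prop-2-en-1-yl)cyclohex-2-en-1-one | C=CC[C@@]1([C@@H](C)C(=O)c2ccc(OC)c(OC)c2)C[C@H](O)C=CC1=O
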